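(The numbers of this flask come from no measurement.)

Start from the number N = 3.13, the capture constant of the first nucleophile times the concentration of it that the open intermediate meets, divided by the solvolysis constant, and read it as the target made per solvolysis product, here for a flask holding the whole charge of first nucleophile.

common to all: gas 13 mM (held); capture agent 0.0100 M; time 2.0 h

| flask | substrate | first nucleophile | remark |
|---|---|---|---|
| theta | 0.10 M | 0.400 M | everything together at the start |
| zeta | 0.10 M | 0.400 M (fed, over 80 min) | all else is in the flask from the start; the feed brings no volume worth counting |
| delta | 0.10 M (fed, over 80 min) | 0.400 M | all else is in the flask from the start; the feed brings no volume worth counting |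

    substrate → open intermediate (k1 = 0.484 min⁻¹)
    first nucleophile + open intermediate → target (k2 = 20.4 M⁻¹ min⁻¹)
    second nucleophile + open intermediate → other capture product (k3 = 2210 M⁻¹ min⁻¹)
    open intermediate → solvolysis product (k4 = 2.61 min⁻¹)
    gas ⇌ second nucleophile, rate k5*(csat - [second nucleophile]) (k5 = 0.173 min⁻¹, csat = 13 mM)
    open intermediate + capture agent → trapped intermediate (k6 = 2.92 M⁻¹ min⁻¹)
    crystals ⇌ target, rate k7*(cs7 - [target]) while solid is left; crystals form when [target] > cs7 (cs7 = 0.077 M, k7 = 0.921 min⁻¹)

- amounts and yields of target count crystals too
- given per volume of solution although it is solid: crystals
- at the start none of second nucleophile is dissolved
- run time (theta): 2.0 h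

- which flask leads in amount of target, in percent of the substrate charged ("all alike" within 1.5 percentage points) (theta / zeta / delta / all alike)
- how much target is there at the end, in percent of the substrate charged: theta
- how much target is there at the end, in percent of the substrate charged: zeta
- how much target is there at the end, in percent of the substrate charged: delta

Reckon N for each flask. Flask theta and flask delta both hold the first nucleophile from the start, so both begin with the N above, and of the intermediate that escapes the second nucleophile, target takes N over one plus N, or 75.8%. In flask zeta the substrate has a lifetime of 2.07 min, and in one lifetime the feed brings 10.3 mM of first nucleophile, so N reckoned at that concentration falls to 0.0807 and target's part of that same intermediate to 7.47%.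

Now test whether N is enough, and see that it is not, since it begins alike in flask theta and flask delta. At saturation the second nucleophile's capture rate over the solvolysis rate is 11.0, larger than N, so ask whether the gas has time to dissolve. Its time constant for dissolving is 5.78 min, which is longer than the substrate's lifetime in flask theta but shorter than the 80 min feed of flask delta. Commit, then, to flask theta leading, with flask delta behind it by an amount this reckoning does not give.

The forecast goes further: theta leads with 64%, against 5.5% for zeta and 28% for delta, because “the substrate opens within minutes, outrunning the gas supply of second nucleophile”.

The simulation gives theta in the lead with 64.5%, then 5.08% for zeta and 27.8% for delta, so the forecast held. Flask delta ends with 62.9% of other capture product, against 12.7% in flask theta. In flask zeta, target per solvolysis product reads 0.0648, below the reckoned N of 0.0807.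

Take next the neighbour of flask zeta, fed 1.6 M of first nucleophile over the same 80 min: the feed multiplies N by 4.00, to 0.323. That flask ends with 16.6% of target and 68.0% of solvolysis product, a ratio of 0.244, again below N.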